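The lactone OCH2 carbon C5 and the oxygen on carbinol carbon C7 stand in a 1,3-relationship across C4 (lactone ring O1–C2–C3–C4–C5, with C7 on C4). Everything rests on disconnecting the C4–C5 bond: a CH2 radical held on the C7 oxygen through a dimethylsilyl tether adds to C4, the β-carbon of a γ-hydroxy enoate. In one operation this forms the C4–C5 bond, closes a 1,2-oxasilolane ring and sets C4 trans to the ring B aryl group on C7. The precursor is the (bromomethyl)dimethylsilyl ether of a methyl (R,E)-4-aryl-4-hydroxybut-2-enoate whose aryl group (ring B) already carries the threo glycerol ether as an acetonide.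

Key step: step 10

Remark (assumption): (R,R)-ProPhenol is taken to deliver the alkynyl group to the Re face of the aryl aldehyde; if the sense proves opposite, the (S,S)-ligand is used in step 7 with no other change.

Labels: ring A is the aryl of the benzyl group on C3, ring B the aryl on C7, ring C the aryl of the glycerol unit (carbons C7'', C8'', C9''). ArB = 4-{[(4S,5S)-4-[4-(benzyloxy)-3-methoxyphenyl]-2,2-dimethyl-1,3-dioxan-5-yl]oxy}-3-methoxyphenyl.

Step 1
Reactants: 1 4-bromo-2-methoxyphenol; 2 bromoacetic acid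
Product: 3 (4-bromo-2-methoxyphenoxy)acetic acid
Conditions: NaOH, H2O, reflux; then HCl
Reagents that add atoms: none
Why: Williamson ether synthesis, in which the phenoxide displaces bromide from the bromoacetate carboxylate by SN2; no stereocentre is involved.

Step 2
Reactants: 3 (4-bromo-2-methoxyphenoxy)acetic acid; 4 (R)-4-benzyloxazolidin-2-one
Product: 6 (R)-4-benzyl-3-[(4-bromo-2-methoxyphenoxy)acetyl]oxazolidin-2-one, via mixed pivalic anhydride 5 (not isolated)
Conditions: PivCl, Et3N, THF, −20 °C; then LiCl, 4, −20 °C → rt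
Reagents that add atoms: pivaloyl chloride, CC(C)(C)C(=O)Cl (kept only in 5)
Why: N-acylation of the oxazolidinone through a mixed anhydride, with attack at the less hindered aryloxyacetyl carbonyl.

Step 3
Reactants: 6 (R)-4-benzyl-3-[(4-bromo-2-methoxyphenoxy)acetyl]oxazolidin-2-one; 7 4-(benzyloxy)-3-methoxybenzaldehyde (O-benzylvanillin)
Product: 9 (R)-4-benzyl-3-[(2R,3S)-3-[4-(benzyloxy)-3-methoxyphenyl]-2-(4-bromo-2-methoxyphenoxy)-3-hydroxypropanoyl]oxazolidin-2-one, via dibutylboron Z-enolate 8 (not isolated)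
Conditions: Bu2BOTf, i-Pr2NEt, CH2Cl2, −78 → 0 °C; 7, −78 → 0 °C; then pH 7 buffer, MeOH, 30% H2O2, 0 °C
Reagents that add atoms: dibutylboron triflate, CCCCB(CCCC)OS(=O)(=O)C(F)(F)F (kept only in 8)
Why: Evans syn aldol reaction, in which the Z-boron enolate reacts through a chair transition state on the face away from the benzyl group of the (R)-auxiliary, setting C8'' and C7'' in the syn (threo) relationship with the absolute sense of the target.

Step 4
Reactants: 9 the syn aldol imide
Product: 10 (1S,2S)-1-[4-(benzyloxy)-3-methoxyphenyl]-2-(4-bromo-2-methoxyphenoxy)propane-1,3-diol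
Conditions: LiBH4, THF, MeOH (1 equiv), 0 °C; then H2O
Reagents that add atoms: none
Why: Reductive cleavage of the N-acyloxazolidinone by LiBH4 gives the primary alcohol and releases the auxiliary without touching the aryl bromide, the benzyl ether or either stereocentre (C8'' changes from R to S only because the CIP ranking changes).

Step 5
Reactants: 10 the threo 1,3-diol
Product: 11 (4S,5S)-4-[4-(benzyloxy)-3-methoxyphenyl]-5-(4-bromo-2-methoxyphenoxy)-2,2-dimethyl-1,3-dioxane
Conditions: Me2C(OMe)2, PPTS (cat.), acetone, rt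
Reagents that add atoms: 2,2-dimethoxypropane, COC(C)(C)OC
Why: Acid-catalysed transacetalisation (acetonide formation), which can only give the 1,3-dioxane because the C8'' oxygen is already an aryl ether.

Step 6
Reactants: 11 the aryl bromide acetonide
Product: 13 4-{[(4S,5S)-4-[4-(benzyloxy)-3-methoxyphenyl]-2,2-dimethyl-1,3-dioxan-5-yl]oxy}-3-methoxybenzaldehyde (ArB–CHO), via aryllithium 12 (not isolated)
Conditions: n-BuLi, THF, −78 °C; DMF, −78 → 0 °C; then H2O
Reagents that add atoms: N,N-dimethylformamide, CN(C)C=O; n-butyllithium, [Li]CCCC (lithium kept only in 12)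
Why: Bromine–lithium exchange followed by formylation with DMF, which at −78 °C is faster than benzylic deprotonation and leaves acetonide and benzyl ether intact.

Step 7
Reactants: 13 ArB–CHO; 14 methyl propiolate
Product: 16 methyl (S)-4-hydroxy-4-ArB-but-2-ynoate, via methylzinc alkynylide 15 (not isolated)
Conditions: Me2Zn (3 equiv), (R,R)-ProPhenol (10 mol%), Ph3P=O (20 mol%), toluene, 0–4 °C; then H2O
Reagents that add atoms: dimethylzinc, C[Zn]C (kept only in 15)
Why: Catalytic enantioselective alkynylation of an aryl aldehyde by the dinuclear zinc–ProPhenol complex, whose chiral pocket delivers the alkynylide to the Re face and so sets C7 (S by CIP in the ynoate), the remote dioxane centres exerting no bias.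

Step 8
Reactants: 16 the (S)-γ-hydroxy ynoate
Product: 17 methyl (R,E)-4-hydroxy-4-ArB-but-2-enoate
Conditions: NaAlH2(OCH2CH2OMe)2 (Red-Al), THF, −72 °C; then aq. potassium sodium tartrate
Reagents that add atoms: none
Why: Hydroxyl-directed trans-hydroalumination of the γ-hydroxy ynoate followed by protonation, a known trans-selective reduction that gives the E-enoate and spares the ester at low temperature (C7 keeps its spatial arrangement and is now R because the alkene ranks below the aryl group).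

Step 9
Reactants: 17 the (R,E)-γ-hydroxy enoate; 18 (bromomethyl)chlorodimethylsilane
Product: 19 methyl (R,E)-4-{[(bromomethyl)dimethylsilyl]oxy}-4-ArB-but-2-enoate
Conditions: imidazole, CH2Cl2, 0 °C
Reagents that add atoms: none
Why: O-Silylation of the secondary allylic alcohol with a chlorosilane, with imidazole as a base too weak to isomerise the γ-hydroxy enoate.

Step 10
Reactants: 19 the (bromomethyl)dimethylsilyl ether
Product: 20 methyl 2-[(4S,5R)-5-ArB-2,2-dimethyl-1,2-oxasilolan-4-yl]acetate (trans)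
Conditions: Bu3SnH (slow addition), AIBN (cat.), toluene, 90 °C, 0.01 M
Reagents that add atoms: none
Why: The stannyl radical abstracts bromine, the nucleophilic α-silyl radical adds to the electron-poor enoate β-carbon C4, and the ester-stabilised C3 radical is reduced by Bu3SnH. The closest known reaction type is the tin hydride cyclisation of (bromomethyl)dimethylsilyl ethers of allylic alcohols. The 1,2-oxasilolane ring closes in the 5-exo-trig mode. The new stereocentre C4 is controlled by C7: in the chair-like transition state the ring B aryl group lies pseudo-equatorial, so the CH2CO2Me arm ends trans to it. The step needs 5-exo over 6-endo closure and cyclisation over direct reduction of the C–Br bond. Polarity matching with the enoate and the stabilised adduct radical secure the first, slow stannane addition at high dilution the second.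

Step 11
Reactants: 20 the trans oxasilolane
Product: 22 (R)-4-[(R)-ArB(hydroxy)methyl]dihydrofuran-2(3H)-one, via diol ester 21 (not isolated)
Conditions: KF, KHCO3, 30% H2O2, THF–MeOH, rt; then PPTS (cat.), CH2Cl2, rt
Reagents that add atoms: hydrogen peroxide, OO
Why: Tamao oxidation turns the C5–Si bond into C5–OH with retention and frees the C7 hydroxyl, and lactonisation of the γ-hydroxy ester through the unhindered primary hydroxyl closes the butyrolactone without touching a stereocentre.

Step 12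
Reactants: 22 the hydroxy lactone
Product: 23 (R)-4-[(R)-ArB(triethylsilyloxy)methyl]dihydrofuran-2(3H)-one
Conditions: Et3SiCl, imidazole, DMF, 0 °C → rt
Reagents that add atoms: chlorotriethylsilane, CC[Si](Cl)(CC)CC
Why: Silyl ether formation at the secondary benzylic alcohol under conditions that generate no alkoxide, so that translactonisation cannot intervene.

Step 13
Reactants: 24 4-(benzyloxy)-3-methoxybenzyl alcohol
Product: 25 4-(benzyloxy)-3-methoxybenzyl bromide
Conditions: PBr3, Et2O, 0 °C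
Reagents that add atoms: phosphorus tribromide, BrP(Br)Br
Why: Conversion of a primary benzylic alcohol into the bromide with PBr3 (SN2 on the activated phosphite ester).

Step 14
Reactants: 23 the silyl-protected lactone; 25 4-(benzyloxy)-3-methoxybenzyl bromide
Product: 27 (3R,4R)-3-[4-(benzyloxy)-3-methoxybenzyl]-4-[(R)-ArB(triethylsilyloxy)methyl]dihydrofuran-2(3H)-one, via lithium enolate 26 (not isolated)
Conditions: LiN(SiMe3)2, THF, −78 °C; 25, DMPU, −78 → −30 °C
Reagents that add atoms: lithium bis(trimethylsilyl)amide, [Li]N([Si](C)(C)C)[Si](C)(C)C (lithium kept only in 26)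
Why: Alkylation of a lactone enolate with a benzylic bromide, in which the electrophile approaches C3 anti to the bulky C4 substituent and gives the trans-3,4-disubstituted lactone (C3 R).

Step 15
Reactants: 27 the fully protected lactone
Product: 28 (3R,4R)-3-[4-(benzyloxy)-3-methoxybenzyl]-4-[(R)-{4-[(1S,2S)-1-[4-(benzyloxy)-3-methoxyphenyl]-1,3-dihydroxypropan-2-yl]oxy-3-methoxyphenyl}(hydroxy)methyl]dihydrofuran-2(3H)-one
Conditions: AcOH–THF–H2O (3:1:1), 40 °C
Reagents that add atoms: none
Why: Mild acid hydrolysis cleaves the triethylsilyl ether and the acetonide in one operation while both phenols are still benzylated, so that no quinone methide can arise from the benzylic alcohols.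

Step 16
Reactants: 28 the bis(benzyl ether) triol
Product: 29 CNP0233652.1, (3R,4R)-3-(4-hydroxy-3-methoxybenzyl)-4-[(R)-{4-[(1S,2S)-1,3-dihydroxy-1-(4-hydroxy-3-methoxyphenyl)propan-2-yl]oxy-3-methoxyphenyl}(hydroxy)methyl]dihydrofuran-2(3H)-one
Conditions: H2 (1 atm), 10% Pd/C, EtOAc, rt
Reagents that add atoms: none
Why: Catalytic hydrogenolysis of the two aryl benzyl ethers under neutral conditions, under which the secondary benzylic alcohols, the alkyl aryl ether and the lactone should be retained.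

Compound list
1 | 4-bromo-2-methoxyphenol | COc1cc(Br)ccc1O | starting material
2 | bromoacetic acid | OC(=O)CBr | starting material
3 | (4-bromo-2-methoxyphenoxy)acetic acid | OC(=O)COc1ccc(Br)cc1OC | intermediate
4 | (R)-4-benzyloxazolidin-2-one | O=C1N[C@H](Cc2ccccc2)CO1 | starting material
5 | (4-bromo-2-methoxyphenoxy)acetic pivalic anhydride (not isolated) | CC(C)(C)C(=O)OC(=O)COc1ccc(Br)cc1OC | intermediate
6 | (R)-4-benzyl-3-[(4-bromo-2-methoxyphenoxy)acetyl]oxazolidin-2-one | O=C(COc1ccc(Br)cc1OC)N1[C@H](Cc2ccccc2)COC1=O | intermediate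
7 | 4-(benzyloxy)-3-methoxybenzaldehyde (O-benzylvanillin) | O=Cc1ccc(OCc2ccccc2)c(OC)c1 | starting material
8 | dibutylboron (Z)-enolate of 6 (not isolated) | CCCCB(CCCC)O/C(=C\Oc1ccc(Br)cc1OC)N1[C@H](Cc2ccccc2)COC1=O | intermediate
9 | (R)-4-benzyl-3-[(2R,3S)-3-[4-(benzyloxy)-3-methoxyphenyl]-2-(4-bromo-2-methoxyphenoxy)-3-hydroxypropanoyl]oxazolidin-2-one | Brc1ccc(O[C@@H](C(=O)N2[C@H](Cc3ccccc3)COC2=O)[C@@H](O)c2ccc(OCc3ccccc3)c(OC)c2)c(OC)c1 | intermediate
10 | (1S,2S)-1-[4-(benzyloxy)-3-methoxyphenyl]-2-(4-bromo-2-methoxyphenoxy)propane-1,3-diol | Brc1ccc(O[C@@H](CO)[C@@H](O)c2ccc(OCc3ccccc3)c(OC)c2)c(OC)c1 | intermediate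
11 | (4S,5S)-4-[4-(benzyloxy)-3-methoxyphenyl]-5-(4-bromo-2-methoxyphenoxy)-2,2-dimethyl-1,3-dioxane | Brc1ccc(O[C@H]2COC(C)(C)O[C@H]2c2ccc(OCc3ccccc3)c(OC)c2)c(OC)c1 | intermediate
12 | aryllithium from 11, ArB–Li (not isolated) | [Li]c1ccc(O[C@H]2COC(C)(C)O[C@H]2c2ccc(OCc3ccccc3)c(OC)c2)c(OC)c1 | intermediate
13 | 4-{[(4S,5S)-4-[4-(benzyloxy)-3-methoxyphenyl]-2,2-dimethyl-1,3-dioxan-5-yl]oxy}-3-methoxybenzaldehyde (ArB–CHO) | O=Cc1ccc(O[C@H]2COC(C)(C)O[C@H]2c2ccc(OCc3ccccc3)c(OC)c2)c(OC)c1 | intermediate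
14 | methyl propiolate | C#CC(=O)OC | starting material
15 | methyl 3-(methylzincio)prop-2-ynoate (not isolated) | C[Zn]C#CC(=O)OC | intermediate
16 | methyl (S)-4-hydroxy-4-ArB-but-2-ynoate | O[C@H](C#CC(=O)OC)c1ccc(O[C@H]2COC(C)(C)O[C@H]2c2ccc(OCc3ccccc3)c(OC)c2)c(OC)c1 | intermediate
17 | methyl (R,E)-4-hydroxy-4-ArB-but-2-enoate | O[C@H](/C=C/C(=O)OC)c1ccc(O[C@H]2COC(C)(C)O[C@H]2c2ccc(OCc3ccccc3)c(OC)c2)c(OC)c1 | intermediate
18 | (bromomethyl)chlorodimethylsilane | C[Si](C)(Cl)CBr | starting material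
19 | methyl (R,E)-4-{[(bromomethyl)dimethylsilyl]oxy}-4-ArB-but-2-enoate | BrC[Si](C)(C)O[C@H](/C=C/C(=O)OC)c1ccc(O[C@H]2COC(C)(C)O[C@H]2c2ccc(OCc3ccccc3)c(OC)c2)c(OC)c1 | intermediate
20 | methyl 2-[(4S,5R)-5-ArB-2,2-dimethyl-1,2-oxasilolan-4-yl]acetate, trans (4S only because the silicon-bearing carbon outranks C5; same spatial arrangement as 4R in 22) | C[Si]1(C)C[C@@H](CC(=O)OC)[C@H](c2ccc(O[C@H]3COC(C)(C)O[C@H]3c3ccc(OCc4ccccc4)c(OC)c3)c(OC)c2)O1 | intermediate
21 | methyl (3R,4R)-4-hydroxy-3-(hydroxymethyl)-4-ArB-butanoate (not isolated) | OC[C@@H](CC(=O)OC)[C@@H](O)c1ccc(O[C@H]2COC(C)(C)O[C@H]2c2ccc(OCc3ccccc3)c(OC)c2)c(OC)c1 | intermediate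
22 | (R)-4-[(R)-ArB(hydroxy)methyl]dihydrofuran-2(3H)-one | O=C1OC[C@H]([C@@H](O)c2ccc(O[C@H]3COC(C)(C)O[C@H]3c3ccc(OCc4ccccc4)c(OC)c3)c(OC)c2)C1 | intermediate
23 | (R)-4-[(R)-ArB(triethylsilyloxy)methyl]dihydrofuran-2(3H)-one | O=C1OC[C@H]([C@@H](O[Si](CC)(CC)CC)c2ccc(O[C@H]3COC(C)(C)O[C@H]3c3ccc(OCc4ccccc4)c(OC)c3)c(OC)c2)C1 | intermediate
24 | 4-(benzyloxy)-3-methoxybenzyl alcohol | COc1cc(CO)ccc1OCc1ccccc1 | starting material
25 | 4-(benzyloxy)-3-methoxybenzyl bromide | COc1cc(CBr)ccc1OCc1ccccc1 | intermediate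
26 | lithium enolate of 23 (not isolated) | [Li]OC1=C[C@@H]([C@@H](O[Si](CC)(CC)CC)c2ccc(O[C@H]3COC(C)(C)O[C@H]3c3ccc(OCc4ccccc4)c(OC)c3)c(OC)c2)CO1 | intermediate
27 | (3R,4R)-3-[4-(benzyloxy)-3-methoxybenzyl]-4-[(R)-ArB(triethylsilyloxy)methyl]dihydrofuran-2(3H)-one | COc1cc(C[C@H]2C(=O)OC[C@@H]2[C@@H](O[Si](CC)(CC)CC)c2ccc(O[C@H]3COC(C)(C)O[C@H]3c3ccc(OCc4ccccc4)c(OC)c3)c(OC)c2)ccc1OCc1ccccc1 | intermediate
28 | (3R,4R)-3-[4-(benzyloxy)-3-methoxybenzyl]-4-[(R)-{4-[(1S,2S)-1-[4-(benzyloxy)-3-methoxyphenyl]-1,3-dihydroxypropan-2-yl]oxy-3-methoxyphenyl}(hydroxy)methyl]dihydrofuran-2(3H)-one | COc1cc(C[C@H]2C(=O)OC[C@@H]2[C@@H](O)c2ccc(O[C@@H](CO)[C@@H](O)c3ccc(OCc4ccccc4)c(OC)c3)c(OC)c2)ccc1OCc1ccccc1 | intermediate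
29 | CNP0233652.1, (3R,4R)-3-(4-hydroxy-3-methoxybenzyl)-4-[(R)-{4-[(1S,2S)-1,3-dihydroxy-1-(4-hydroxy-3-methoxyphenyl)propan-2-yl]oxy-3-methoxyphenyl}(hydroxy)methyl]dihydrofuran-2(3H)-one | COc1cc(C[C@H]2C(=O)OC[C@@H]2[C@@H](O)c2ccc(O[C@@H](CO)[C@@H](O)c3ccc(O)c(OC)c3)c(OC)c2)ccc1O | target

Total step count: 16. Longest linear sequence: 15 steps (steps 1–12 and 14–16; step 13 is a one-step side branch).

Steps most likely to fail

Step 10. The tethered radical may be reduced at the C–Br stage before it cyclises, or the chair-like transition state may discriminate poorly between the two faces of C4, so that the cis oxasilolane accompanies the trans one. The fallback sets out from aldehyde 13 (with auxiliary 4) and rejoins at hydroxy lactone 22; it makes the C7–C4 bond by a magnesium-catalysed direct anti aldol reaction in place of steps 7 to 11. Auxiliary 4 is N-acylated (n-BuLi, methyl 4-chloro-4-oxobutanoate, THF, −78 °C) to (R)-4-benzyl-3-(4-methoxy-4-oxobutanoyl)oxazolidin-2-one F1. F1 and 13 with MgCl2 (cat.), Et3N and Me3SiCl in EtOAc should give, through the chelated Z-enolate attacked opposite the benzyl group, the anti aldol as its silyl ether, (R)-4-benzyl-3-[(2S,3R)-2-(2-methoxy-2-oxoethyl)-3-ArB-3-(trimethylsilyloxy)propanoyl]oxazolidin-2-one F2. LiBH4 (THF, MeOH, 0 °C) should cleave the imide in preference to the methyl ester, and the primary alkoxide closes onto that ester to give (R)-4-[(R)-ArB(trimethylsilyloxy)methyl]dihydrofuran-2(3H)-one F3. Keeping the C7 oxygen silylated until the lactone has formed removes any choice between the two hydroxyls. Citric acid in MeOH then gives 22.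

Step 11. Ring closure through the secondary C7 hydroxyl, or base-mediated equilibration of the two possible γ-lactones during the oxidation, may give the regioisomeric 5-aryl lactone. The fallback sets out from oxasilolane 20 and rejoins at silyl-protected lactone 23, so that step 12 falls away; it differentiates the two hydroxyls before any lactone can form. The oxidation is run with LiOH added, so that the ester is saponified and (3R,4R)-4-hydroxy-3-(hydroxymethyl)-4-ArB-butanoic acid F4 is obtained as its lithium salt. Exhaustive silylation (Et3SiCl, imidazole, DMF; then K2CO3, MeOH–H2O to cleave the silyl ester) gives (3R,4R)-4-(triethylsilyloxy)-3-[(triethylsilyloxy)methyl]-4-ArB-butanoic acid F5. PPTS in MeOH–CH2Cl2 at 0 °C should remove the primary silyl ether selectively, and the liberated γ-hydroxy acid lactonises to 23.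

Step 7. Facial selectivity in the alkynyl transfer may be insufficient on this heavily substituted aryl aldehyde, and the C7 epimer would then travel through the route as a hard-to-separate diastereomer. The fallback sets out from aldehyde 13 and rejoins at ynoate 16; it sets C7 by reagent-controlled reduction instead of addition. Lithiated methyl propiolate (LiN(SiMe3)2, THF, −78 °C) adds to 13 without control to give methyl 4-hydroxy-4-ArB-but-2-ynoate as a mixture of C7 epimers F6. MnO2 in CH2Cl2 oxidises it to methyl 4-oxo-4-ArB-but-2-ynoate F7. Midland reduction with (S)-Alpine-Borane (B-isopinocampheyl-9-borabicyclo[3.3.1]nonane from (−)-α-pinene), for which the alkynyl group is the small substituent, should then give 16.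

Further compounds
F1 | step 10 | (R)-4-benzyl-3-(4-methoxy-4-oxobutanoyl)oxazolidin-2-one | COC(=O)CCC(=O)N1[C@H](Cc2ccccc2)COC1=O
F2 | step 10 | (R)-4-benzyl-3-[(2S,3R)-2-(2-methoxy-2-oxoethyl)-3-ArB-3-(trimethylsilyloxy)propanoyl]oxazolidin-2-one | O=C(N1[C@H](Cc2ccccc2)COC1=O)[C@@H](CC(=O)OC)[C@@H](O[Si](C)(C)C)c1ccc(O[C@H]2COC(C)(C)O[C@H]2c2ccc(OCc3ccccc3)c(OC)c2)c(OC)c1
F3 | step 10 | (R)-4-[(R)-ArB(trimethylsilyloxy)methyl]dihydrofuran-2(3H)-one | O=C1OC[C@H]([C@@H](O[Si](C)(C)C)c2ccc(O[C@H]3COC(C)(C)O[C@H]3c3ccc(OCc4ccccc4)c(OC)c3)c(OC)c2)C1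
F4 | step 11 | (3R,4R)-4-hydroxy-3-(hydroxymethyl)-4-ArB-butanoic acid | OC[C@@H](CC(=O)O)[C@@H](O)c1ccc(O[C@H]2COC(C)(C)O[C@H]2c2ccc(OCc3ccccc3)c(OC)c2)c(OC)c1
F5 | step 11 | (3R,4R)-4-(triethylsilyloxy)-3-[(triethylsilyloxy)methyl]-4-ArB-butanoic acid | CC[Si](CC)(CC)OC[C@@H](CC(=O)O)[C@@H](O[Si](CC)(CC)CC)c1ccc(O[C@H]2COC(C)(C)O[C@H]2c2ccc(OCc3ccccc3)c(OC)c2)c(OC)c1
F6 | step 7 | methyl 4-hydroxy-4-ArB-but-2-ynoate, mixture of C7 epimers | OC(C#CC(=O)OC)c1ccc(O[C@H]2COC(C)(C)O[C@H]2c2ccc(OCc3ccccc3)c(OC)c2)c(OC)c1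
F7 | step 7 | methyl 4-oxo-4-ArB-but-2-ynoate | O=C(C#CC(=O)OC)c1ccc(O[C@H]2COC(C)(C)O[C@H]2c2ccc(OCc3ccccc3)c(OC)c2)c(OC)c1
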